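Labdane numbering (C1–C20) is used for the target and for every intermediate, including the pinane-derived ones. Compound numbers are those of the steps below.

## Analysis of the target

The target 21 is the (S)-3-methylpentanoate of a labdane-type diterpene diol of the enantiomeric (ent) series: a trans-fused decalin (ring A: C1–C5 and C10; ring B: C5–C10) whose C9 carries a five-carbon chain ending in an (E)-trisubstituted allylic C15–O ester. The core has four stereocentres, C3 (S), C5 (S), C9 (R) and C10 (S), and the acyl part a fifth. C10 is quaternary and lies between C5 and C9; its methyl group is axial, trans to H5 (trans fusion) and cis to the equatorial C9 chain. The C3 hydroxyl is axial, trans to the C10 methyl and next to the C4 gem-dimethyl group; it is the less stable C3 epimer and, being neopentylic, cannot be inverted by substitution. Sensitive groups are the allylic ester (ionization, hydrolysis), the C7=C8 alkene, which acid can move to C8=C9, and the neopentyl alcohol under strongly acidic conditions. The difficulties are the quaternary C10 in the right absolute sense beside two stereocentres, the position of the ring alkene, the axial alcohol and the E geometry at C13=C14. The strategy rests on the fact that ring B is already contained in (1S,5S)-verbenone 3: the enone carbonyl is C8, its α-carbon C9, its β-carbon C10 with the C10 methyl, the bridgeheads are C5 and C7, the methylene bridge is C6, and the dimethyl-substituted bridge is C4, held on C5 with the configuration the target needs. Only the cyclobutane bond C4–C7 is foreign to the target, and it is a strained bond α to the ketone.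

## Retrosynthetic reasoning

The ester bond C15–O is cut first, to diol 19 and acid 20. The allylic ester is the most fragile group, and the acid carries the one stereocentre the core cannot control, so both enter last. The forward reaction has to acylate the primary allylic hydroxyl and leave the axial, neopentylic C3 hydroxyl alone.

Diol 19 is traced to ethyl ester 18 by reduction, and the C13=C14 bond to a phosphonate olefination of a methyl ketone. This cut is made early, on the bicyclic diketone 7, giving 8. A free C13 ketone would be a 1,5-diketone partner of the C8 ketone and open to aldol closure in every acid or base step that follows. The β,β-disubstituted enoate is a poor electrophile and a poor hydrogen-atom acceptor. The forward reaction must take the methyl ketone beside the hindered ring ketone and give the E isomer.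

The axial C3 alcohol of 18 is cut back to ketone 17, and 17 to the C3 epimer mixture 16. The ring closure that creates C3 does not control it, so its configuration is set by the direction of hydride delivery to a ketone.

The C8–C17 bond of 16 is cut to enol triflate 15, which comes from ketone 13 by enolization towards C7. The double bond is thus placed by the regiochemistry of a deprotonation. Dehydration of a tertiary alcohol would give ring and exocyclic alkenes together.

Ketone 13 is the C9 epimer of mixture 12 in which the chain is equatorial. C9 is α to the C8 ketone and the only enolizable stereocentre of the core, so it is left to equilibration and is asked of no bond-forming step.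

Ring A of 12 is opened at C3–C4 to the isopropenyl keto aldehyde 11. C4 can be reached as a tertiary radical from a 1,1-disubstituted alkene, and C3 as a carbonyl carbon then carries the oxygen the target needs. The trans fusion is already fixed by C5 and C10, so the closure creates only C3. The forward reaction is a hydrogen-atom-transfer-initiated 6-exo addition of the C4 radical to the aldehyde.

In 11 the isopropenyl group on C5 and the C8 ketone are the two ends of a broken cyclobutane; reconnecting C4 to C7 gives the bicyclic ketone 8. Forward, a silyl iodide opens the bond α to the ketone at its tertiary end and a base-induced elimination leaves the isopropenyl group, with C5 unchanged. The acetal on C3 cannot be expected to outlast this reagent, and the sequence is ordered to use that. The aldehyde is released in the same step and consumed in the next, and all enolate chemistry at C8 is done afterwards on the decalin, not on a monocyclic ketone carrying a free aldehyde.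

Diketone 7 is cut at C1–C10 and C9–C11 into 3, the organomagnesium reagent 2 and the α-silyl enone 4. Both bonds lie on the enone of 3, so one conjugate addition with enolate trapping makes them. The gem-dimethyl bridge decides the face at C10, and the enolate can only be the C8–C9 enolate because C7 is a bridgehead. This gives the quaternary centre, the three missing carbons of ring A and four of the five side-chain carbons.

Reagent 2 comes from bromide 1 by metal insertion.

## Alternatives that were turned down

Alternative 1: Ring B is cut at C9–C10, with an aromatic ring as the future ring A.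
- **Forward key step:** a chiral iridium phosphoramidite catalyst ionizes the dienyl carbonate of phenol A2, and the para carbon of the phenolate (C10, bearing the methyl) attacks the substituted allyl terminus C9. This closes ring B as the cross-conjugated dienone A1.
- **For:** C9 and the quaternary C10 are set in one catalytic asymmetric step from an achiral precursor. The C7=C8 alkene with its methyl is already in place, and the vinyl group on C9 is a handle for the chain.
- **Against:** the ortho carbon C4 is also methyl-substituted and also six atoms from C9, so it competes with C10, as does the phenol oxygen. The allyl unit is part of a pentadienyl system, so the site of attack and the Z geometry of C7=C8 are both at risk. A1 lacks the second C4 methyl and the C5 stereocentre. A reductive methylation, saturation of C1=C2 and the C3 reduction would have to be done on a molecule with four π systems.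
- **Comparison:** it is stronger at C9 (set kinetically by the catalyst, where the chosen route relies on equilibration) and on the ring alkene (no triflate chemistry). The chosen route takes C5, C10 and the complete C4 gem-dimethyl group from 3, with a stereochemical outcome that rests on a rigid bicycle and not on catalyst selectivity among competing nucleophilic sites.

Alternative 2: Both rings are cut at once, at C5–C10 and C8–C9.
- **Forward key step:** a dialkylaluminium chloride chelated to the N-acyl oxazolidinone of triene A4 promotes an intramolecular Diels–Alder reaction of the (E)-3-methylenoyl unit with the (E,E)-diene, giving the trans-decalin A3.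
- **For:** two rings and C5, C9 and C10 arise in one step from an acyclic precursor. The C3 ketone is present from the start, so no late closure of ring A is needed.
- **Against:** the dienophile is β,β-disubstituted and must form the quaternary C10, and the diene terminus C5 is neopentylic beside C4; both slow the cycloaddition. The C3 ketone in the tether competes for the Lewis acid. A3 has its alkene at C6=C7 and a C8 methyl stereocentre that must be erased by moving the alkene to C7=C8. The acyl carbon is only C11, so C12–C16 must still be attached next to the hindered C9.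
- **Comparison:** it is stronger in ring construction and needs no radical closure. The chosen route places the ring alkene through an enol triflate, brings C11–C13 and C16 in with the key step, and uses an inexpensive terpene where this route needs a stoichiometric auxiliary.

Alternative 3: Ring B is cut at C9–C10 and C7–C8, with C11 tethered to the C3 oxygen.
- **Forward key step:** on heating, the alkynoate of ester A6 adds across the C10=C5–C6=C7 diene from the face of the C3 oxygen, giving the lactone-bridged 1,4-diene A5.
- **For:** it is the only plan that uses the axial C3 oxygen constructively. The tether delivers C9 cis to the oxygen, so the trans relation of hydroxyl and C10 methyl arises directly and no oxidation–reduction at C3 is needed. C17 and C11 come with the dienophile.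
- **Against:** the ester tether must adopt its disfavoured s-cis form in a seven-membered bridging transition state that also creates the quaternary C10, so forcing conditions are likely. A5 still lacks both C5 and C9: the C5=C6 alkene must be reduced to the trans fusion, and the tetrasubstituted C8=C9 alkene moved to C7=C8 with protonation of C9 from the right face. The enantiopure alcohol of A6 needs its own asymmetric synthesis.
- **Comparison:** it is stronger at C3 and on C17. The chosen route has C5 and C10 fixed from the first step and leaves only an epimerizable C9 and a reducible C3.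

Key step: step 2

Assumption: 4 is taken as a purchasable reagent.
Remark: compounds 7 to 12 are carried as mixtures at the epimerizable C9 and compounds 12 to 16 as mixtures at C3; the two centres are fixed in steps 6 and 10.

## Route

Step 1
Reactants: 1 2-(2-bromoethyl)-1,3-dioxolane
Product: 2 [2-(1,3-dioxolan-2-yl)ethyl]magnesium bromide (THF solution, titrated and used at once)
Conditions: Mg turnings (activated with 1,2-dibromoethane), THF, 20–30 °C
Reagents that add atoms: magnesium, [Mg]
Why: Grignard formation by insertion of magnesium into the primary C–Br bond; the acetal is inert to the organomagnesium centre as long as the solution stays near room temperature, above which this reagent is prone to decompose.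

Step 2
Reactants: 3 (1S,5S)-(−)-verbenone; 2 [2-(1,3-dioxolan-2-yl)ethyl]magnesium bromide; 4 3-(trimethylsilyl)but-3-en-2-one
Product: 7 4-[2-(1,3-dioxolan-2-yl)ethyl]-4,6,6-trimethyl-3-(3-oxobutyl)bicyclo[3.1.1]heptan-2-one (C5 and C10 as in 21; C9 epimers), via bromomagnesium enolate 5 (not isolated), via α-silyl diketone 6 (not isolated)
Conditions: CuBr·SMe2 (10 mol %), 2 (1.3 equiv), THF, −40 → −20 °C; 4 (1.5 equiv), −78 → −20 °C; then MeOH, K2CO3, 0 °C
Reagents that add atoms: none
Why: Transmetalation of 2 to copper and 1,4-addition to the enone of 3 (copper-catalysed conjugate addition of an organomagnesium reagent to a β,β-disubstituted enone) form C1–C10 and leave the bromomagnesium enolate 5. C10 is the only stereocentre the step must set: the gem-dimethyl bridge of the rigid bicycle covers one face of the enone, so the chain should enter from the face of the methylene bridge, which places it trans to C4 and the C10 methyl cis to C4, the arrangement of the trans ring fusion. The enolate is regiodefined at C8–C9 and cannot equilibrate, since the other α-carbon C7 is a bridgehead. Michael addition of 5 to 4 forms C9–C11, and the silyl group stabilizes the resulting enolate, which suppresses proton transfer, a second addition and polymerization of the acceptor (closest known type: conjugate addition followed by enolate trapping with an α-silyl vinyl ketone). Methanolic K2CO3 removes the silyl group of 6 by attack at silicon, under conditions that should be too mild for aldol closure onto the hindered ring ketone. No ring is closed. The step needs 1,4- over 1,2-addition, which copper secures, and facial selectivity at C10, which the bridge secures; C9 is expected to form mainly anti to the bridge, that is epimeric to the target, but it is α to the ketone and is corrected in step 6.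

Step 3
Reactants: 7 4-[2-(1,3-dioxolan-2-yl)ethyl]-4,6,6-trimethyl-3-(3-oxobutyl)bicyclo[3.1.1]heptan-2-one
Product: 8 ethyl (2E)-5-{4-[2-(1,3-dioxolan-2-yl)ethyl]-4,6,6-trimethyl-2-oxobicyclo[3.1.1]heptan-3-yl}-3-methylpent-2-enoate (C9 epimers)
Conditions: (EtO)2P(O)CH2CO2Et (2.0 equiv), NaH (1.8 equiv), THF, 0 → 45 °C
Reagents that add atoms: triethyl phosphonoacetate, CCOC(=O)CP(=O)(OCC)OCC
Why: Horner–Wadsworth–Emmons olefination: the stabilized phosphonate anion should add to the unhindered methyl ketone and not to the ring ketone, which is flanked by a bridgehead and by C9 next to the quaternary C10; the E isomer (ester trans to the C12 chain) should predominate and any Z isomer is removed by chromatography. The C13 ketone is converted here so that no 1,5-diketone enters the acid and base steps that follow.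

Step 4
Reactants: 8 ethyl (2E)-5-{4-[2-(1,3-dioxolan-2-yl)ethyl]-4,6,6-trimethyl-2-oxobicyclo[3.1.1]heptan-3-yl}-3-methylpent-2-enoate
Product: 11 ethyl (2E)-3-methyl-5-[2-methyl-6-oxo-2-(3-oxopropyl)-3-(prop-1-en-2-yl)cyclohexyl]pent-2-enoate (C5 and C10 as in 21; C9 epimers), via iodo silyl enol ether 9 (not isolated), via isopropenyl silyl enol ether 10 (not isolated)
Conditions: Me3SiI (3.5 equiv), CH2Cl2, −20 → 0 °C; DBU (6 equiv), 0 °C → rt; then 1 M HCl, THF, 0 °C
Reagents that add atoms: water, O
Why: Silylation of the C8 carbonyl and attack of iodide at the tertiary C4 cleave the strained C4–C7 bond (iodide-assisted opening of a cyclobutyl ketone of the pinane type) to the C7=C8 silyl enol ether 9, and the same reagent opens the dioxolane to an α-iodo ether. DBU removes hydrogen iodide from the tertiary iodide towards a methyl group, since six methyl hydrogens compete with the single H5 shielded by the quaternary C10, and from the α-iodo ether while both carbonyl groups are still masked (10); cold aqueous acid then returns the ketone and the aldehyde. C5 and C10 are not touched.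

Step 5
Reactants: 11 ethyl (2E)-3-methyl-5-[2-methyl-6-oxo-2-(3-oxopropyl)-3-(prop-1-en-2-yl)cyclohexyl]pent-2-enoate
Product: 12 ethyl (2E)-5-(6-hydroxy-5,5,8a-trimethyl-2-oxodecahydronaphthalen-1-yl)-3-methylpent-2-enoate (trans-fused; C5 and C10 as in 21; C3 and C9 epimers)
Conditions: Fe(acac)3 (0.5 equiv), PhSiH3 (2.5 equiv), EtOH, 60 °C, Ar
Reagents that add atoms: none
Why: Hydrogen-atom transfer from an iron hydride to the 1,1-disubstituted alkene gives the tertiary C4 radical, which adds to the aldehyde carbon C3 in a 6-exo-trig closure through a chair with C1 and C4 equatorial on ring B; divalent iron reduces the alkoxy radical and ethanol protonates it (hydrogen-atom-transfer radical cyclization of alkenes onto carbonyl groups). The trans fusion follows from C5 and C10, C3 is not controlled, and the trisubstituted enoate and the ring ketone should react more slowly than the isopropenyl group and the aldehyde.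

Step 6
Reactants: 12 ethyl (2E)-5-(6-hydroxy-5,5,8a-trimethyl-2-oxodecahydronaphthalen-1-yl)-3-methylpent-2-enoate (C3 and C9 epimers)
Product: 13 ethyl (2E)-5-(6-hydroxy-5,5,8a-trimethyl-2-oxodecahydronaphthalen-1-yl)-3-methylpent-2-enoate with the C9 chain equatorial (C5, C9 and C10 as in 21; C3 epimers)
Conditions: p-TsOH·H2O (0.2 equiv), EtOH, 50 °C
Reagents that add atoms: none
Why: Acid-catalysed enolization, which prefers the more substituted C8=C9 enol, equilibrates C9; the epimer with the chain equatorial and cis to the axial C10 methyl avoids the syn-axial contacts with H5 and H7 and should predominate, and it has the configuration of 21. Acid is chosen over alkoxide to leave the enoate geometry alone, and the minor epimer can be resubmitted.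

Step 7
Reactants: 13 ethyl (2E)-5-(6-hydroxy-5,5,8a-trimethyl-2-oxodecahydronaphthalen-1-yl)-3-methylpent-2-enoate (C9 as in 21)
Product: 15 ethyl (2E)-5-[6-hydroxy-5,5,8a-trimethyl-2-(trifluoromethylsulfonyloxy)-1,4,4a,5,6,7,8,8a-octahydronaphthalen-1-yl]-3-methylpent-2-enoate (C3 epimers), via dilithium alkoxide enolate 14 (not isolated)
Conditions: LiN(SiMe3)2 (2.4 equiv), THF, −78 °C; 2-[N,N-bis(trifluoromethylsulfonyl)amino]-5-chloropyridine (1.2 equiv), −78 → −30 °C; H2O
Reagents that add atoms: 2-[N,N-bis(trifluoromethylsulfonyl)amino]-5-chloropyridine, FC(F)(F)S(=O)(=O)N(c1ccc(Cl)cn1)S(=O)(=O)C(F)(F)F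
Why: The first equivalent of base forms the C3 lithium alkoxide and the second removes a C7 proton (kinetic enolization at the methylene group; H9 is tertiary and neopentylic); the N-pyridyl triflimide then traps the enolate on oxygen at low temperature, where the hindered alkoxide should not be sulfonylated.

Step 8
Reactants: 15 ethyl (2E)-5-[6-hydroxy-5,5,8a-trimethyl-2-(trifluoromethylsulfonyloxy)-1,4,4a,5,6,7,8,8a-octahydronaphthalen-1-yl]-3-methylpent-2-enoate
Product: 16 ethyl (2E)-5-(6-hydroxy-2,5,5,8a-tetramethyl-1,4,4a,5,6,7,8,8a-octahydronaphthalen-1-yl)-3-methylpent-2-enoate (C3 epimers)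
Conditions: MeZnCl (4 equiv), Pd(PPh3)4 (5 mol %), THF, 50 °C
Reagents that add atoms: methylzinc chloride, C[Zn]Cl
Why: Negishi coupling: zerovalent palladium inserts into the C8–O bond of the enol triflate, MeZnCl transfers the methyl group and reductive elimination forms C8–C17 with the double bond fixed at C7=C8; the organozinc reagent tolerates the ester, and one equivalent is consumed by the hydroxyl.

Step 9
Reactants: 16 ethyl (2E)-5-(6-hydroxy-2,5,5,8a-tetramethyl-1,4,4a,5,6,7,8,8a-octahydronaphthalen-1-yl)-3-methylpent-2-enoate
Product: 17 ethyl (2E)-3-methyl-5-(2,5,5,8a-tetramethyl-6-oxo-1,4,4a,5,6,7,8,8a-octahydronaphthalen-1-yl)pent-2-enoate (C5, C9 and C10 as in 21)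
Conditions: DMP (1,1,1-triacetoxy-1,2-benziodoxol-3-one, 1.5 equiv), CH2Cl2, rt
Reagents that add atoms: none
Why: Hypervalent-iodine oxidation of the secondary alcohol; both C3 epimers converge on one ketone, and neither alkene nor the ester reacts.

Step 10
Reactants: 17 ethyl (2E)-3-methyl-5-(2,5,5,8a-tetramethyl-6-oxo-1,4,4a,5,6,7,8,8a-octahydronaphthalen-1-yl)pent-2-enoate
Product: 18 ethyl (2E)-5-[(1R,4aS,6S,8aS)-6-hydroxy-2,5,5,8a-tetramethyl-1,4,4a,5,6,7,8,8a-octahydronaphthalen-1-yl]-3-methylpent-2-enoate
Conditions: LiBH(s-Bu)3 (1.3 equiv), THF, −78 °C; H2O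
Reagents that add atoms: none
Why: The bulky trialkylborohydride should deliver hydride along the equatorial direction, since the axial line is blocked by the axial hydrogens on C1 and C5; this leaves the hydroxyl axial and trans to the C10 methyl (3S), and at −78 °C a β,β-disubstituted enoate should not be reduced. Any equatorial alcohol can be returned through step 9.

Step 11
Reactants: 18 ethyl (2E)-5-[(1R,4aS,6S,8aS)-6-hydroxy-2,5,5,8a-tetramethyl-1,4,4a,5,6,7,8,8a-octahydronaphthalen-1-yl]-3-methylpent-2-enoate
Product: 19 (2E)-5-[(1R,4aS,6S,8aS)-6-hydroxy-2,5,5,8a-tetramethyl-1,4,4a,5,6,7,8,8a-octahydronaphthalen-1-yl]-3-methylpent-2-en-1-ol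
Conditions: i-Bu2AlH (3.5 equiv), CH2Cl2, −78 → −40 °C; aq. KNaC4H4O6
Reagents that add atoms: none
Why: i-Bu2AlH reduces the unsaturated ester in the 1,2 sense to the allylic alcohol without touching either alkene; the excess allows for the free hydroxyl.

Step 12
Reactants: 19 (2E)-5-[(1R,4aS,6S,8aS)-6-hydroxy-2,5,5,8a-tetramethyl-1,4,4a,5,6,7,8,8a-octahydronaphthalen-1-yl]-3-methylpent-2-en-1-ol; 20 (S)-3-methylpentanoic acid
Product: 21 (2E)-5-[(1R,4aS,6S,8aS)-6-hydroxy-2,5,5,8a-tetramethyl-1,4,4a,5,6,7,8,8a-octahydronaphthalen-1-yl]-3-methylpent-2-en-1-yl (3S)-3-methylpentanoate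
Conditions: 20 (1.05 equiv), EDC·HCl (1.2 equiv), DMAP (0.1 equiv), CH2Cl2, 0 °C
Reagents that add atoms: none
Why: Carbodiimide esterification with DMAP catalysis (Steglich esterification): the primary allylic hydroxyl should react far faster than the axial C3 hydroxyl beside the gem-dimethyl group, and the stereocentre of 20 is β to the carbonyl and cannot epimerize.

## Compound list

1 | 2-(2-bromoethyl)-1,3-dioxolane | BrCCC1OCCO1 | starting material
2 | [2-(1,3-dioxolan-2-yl)ethyl]magnesium bromide | Br[Mg]CCC1OCCO1 | intermediate
3 | (1S,5S)-(−)-verbenone, 4,6,6-trimethylbicyclo[3.1.1]hept-3-en-2-one | O=C1C=C(C)[C@@H]2C[C@H]1C2(C)C | starting material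
4 | 3-(trimethylsilyl)but-3-en-2-one | CC(=O)C(=C)[Si](C)(C)C | starting material
5 | bromomagnesium 4-[2-(1,3-dioxolan-2-yl)ethyl]-4,6,6-trimethylbicyclo[3.1.1]hept-2-en-2-olate (formed in the flask; C10 as in 21) | C1=C(O[Mg]Br)[C@H]2C[C@H](C2(C)C)[C@@]1(C)CCC3OCCO3 | intermediate
6 | 4-[2-(1,3-dioxolan-2-yl)ethyl]-4,6,6-trimethyl-3-[3-oxo-2-(trimethylsilyl)butyl]bicyclo[3.1.1]heptan-2-one (formed in the flask) | CC(=O)C([Si](C)(C)C)CC1C(=O)[C@H]2C[C@H](C2(C)C)[C@@]1(C)CCC3OCCO3 | intermediate
7 | 4-[2-(1,3-dioxolan-2-yl)ethyl]-4,6,6-trimethyl-3-(3-oxobutyl)bicyclo[3.1.1]heptan-2-one (C5 and C10 as in 21; C9 epimers) | CC(=O)CCC1C(=O)[C@H]2C[C@H](C2(C)C)[C@@]1(C)CCC3OCCO3 | intermediate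
8 | ethyl (2E)-5-{4-[2-(1,3-dioxolan-2-yl)ethyl]-4,6,6-trimethyl-2-oxobicyclo[3.1.1]heptan-3-yl}-3-methylpent-2-enoate (C9 epimers) | CCOC(=O)/C=C(\C)CCC1C(=O)[C@H]2C[C@H](C2(C)C)[C@@]1(C)CCC3OCCO3 | intermediate
9 | ethyl (2E)-5-{3-(2-iodopropan-2-yl)-2-[3-iodo-3-(2-trimethylsilyloxyethoxy)propyl]-2-methyl-6-(trimethylsilyloxy)cyclohex-5-en-1-yl}-3-methylpent-2-enoate (formed in the flask) | CCOC(=O)/C=C(\C)CCC1C(O[Si](C)(C)C)=CC[C@H](C(C)(C)I)[C@@]1(C)CCC(I)OCCO[Si](C)(C)C | intermediate
10 | ethyl (2E)-3-methyl-5-{2-methyl-3-(prop-1-en-2-yl)-6-(trimethylsilyloxy)-2-[3-(2-trimethylsilyloxyethoxy)prop-2-en-1-yl]cyclohex-5-en-1-yl}pent-2-enoate (formed in the flask) | CCOC(=O)/C=C(\C)CCC1C(O[Si](C)(C)C)=CC[C@H](C(C)=C)[C@@]1(C)CC=COCCO[Si](C)(C)C | intermediate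
11 | ethyl (2E)-3-methyl-5-[2-methyl-6-oxo-2-(3-oxopropyl)-3-(prop-1-en-2-yl)cyclohexyl]pent-2-enoate (C5 and C10 as in 21; C9 epimers) | CCOC(=O)/C=C(\C)CCC1C(=O)CC[C@H](C(C)=C)[C@@]1(C)CCC=O | intermediate
12 | ethyl (2E)-5-(6-hydroxy-5,5,8a-trimethyl-2-oxodecahydronaphthalen-1-yl)-3-methylpent-2-enoate (trans-fused; C3 and C9 epimers) | CCOC(=O)/C=C(\C)CCC1C(=O)CC[C@@H]2C(C)(C)C(O)CC[C@@]12C | intermediate
13 | ethyl (2E)-5-(6-hydroxy-5,5,8a-trimethyl-2-oxodecahydronaphthalen-1-yl)-3-methylpent-2-enoate (C5, C9 and C10 as in 21; C3 epimers) | CCOC(=O)/C=C(\C)CC[C@@H]1C(=O)CC[C@@H]2C(C)(C)C(O)CC[C@@]12C | intermediate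
14 | dilithium C3 alkoxide and C7=C8 enolate of 13 (formed in the flask) | CCOC(=O)/C=C(\C)CC[C@@H]1C(O[Li])=CC[C@@H]2C(C)(C)C(O[Li])CC[C@@]12C | intermediate
15 | ethyl (2E)-5-[6-hydroxy-5,5,8a-trimethyl-2-(trifluoromethylsulfonyloxy)-1,4,4a,5,6,7,8,8a-octahydronaphthalen-1-yl]-3-methylpent-2-enoate (C3 epimers) | CCOC(=O)/C=C(\C)CC[C@@H]1C(OS(=O)(=O)C(F)(F)F)=CC[C@@H]2C(C)(C)C(O)CC[C@@]12C | intermediate
16 | ethyl (2E)-5-(6-hydroxy-2,5,5,8a-tetramethyl-1,4,4a,5,6,7,8,8a-octahydronaphthalen-1-yl)-3-methylpent-2-enoate (C3 epimers) | CCOC(=O)/C=C(\C)CC[C@@H]1C(C)=CC[C@@H]2C(C)(C)C(O)CC[C@@]12C | intermediate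
17 | ethyl (2E)-3-methyl-5-(2,5,5,8a-tetramethyl-6-oxo-1,4,4a,5,6,7,8,8a-octahydronaphthalen-1-yl)pent-2-enoate (C5, C9 and C10 as in 21) | CCOC(=O)/C=C(\C)CC[C@@H]1C(C)=CC[C@@H]2C(C)(C)C(=O)CC[C@@]12C | intermediate
18 | ethyl (2E)-5-[(1R,4aS,6S,8aS)-6-hydroxy-2,5,5,8a-tetramethyl-1,4,4a,5,6,7,8,8a-octahydronaphthalen-1-yl]-3-methylpent-2-enoate | CCOC(=O)/C=C(\C)CC[C@@H]1C(C)=CC[C@@H]2C(C)(C)[C@@H](O)CC[C@@]12C | intermediate
19 | (2E)-5-[(1R,4aS,6S,8aS)-6-hydroxy-2,5,5,8a-tetramethyl-1,4,4a,5,6,7,8,8a-octahydronaphthalen-1-yl]-3-methylpent-2-en-1-ol | OC/C=C(\C)CC[C@@H]1C(C)=CC[C@@H]2C(C)(C)[C@@H](O)CC[C@@]12C | intermediate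
20 | (S)-3-methylpentanoic acid | CC[C@H](C)CC(=O)O | starting material
21 | (2E)-5-[(1R,4aS,6S,8aS)-6-hydroxy-2,5,5,8a-tetramethyl-1,4,4a,5,6,7,8,8a-octahydronaphthalen-1-yl]-3-methylpent-2-en-1-yl (3S)-3-methylpentanoate, labdane numbering (3S,5S,9R,10S) | CC[C@H](C)CC(=O)OC/C=C(\C)CC[C@@H]1C(C)=CC[C@@H]2C(C)(C)[C@@H](O)CC[C@@]12C | target

## Step count and least certain steps

Total step count: 12. Longest linear sequence: 12 steps (1 → 21); 11 steps from 3.

Step 2 (key step). The enolate carbon C9 is neopentylic, next to the newly formed quaternary C10. The most likely failure is that the magnesium enolate is protonated or recovered and does not add to 4, or that 4 polymerizes. The copper-catalysed addition to the β,β-disubstituted enone may also be slow without silyl activation. The fallback separates the two bond formations. It sets out from 3 and 2: the conjugate addition is run with CuBr·SMe2 and Me3SiCl in THF, which accelerates the addition and delivers the trimethylsilyl enol ether F1. MeLi in THF then cleaves the O–Si bond to the lithium enolate F2, which is added to 4 at −78 °C. The adduct is 6, and treatment with MeOH and K2CO3 brings the sequence back to 7.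

Step 4. The likely failures are loss of regiocontrol in the elimination (the tetrasubstituted isopropylidene alkene would destroy C5), reversible iodide addition to the enoate with loss of its geometry, and capture of the C4 electrophile by the oxygen of the unmasked C3 carbonyl. The fallback avoids both the iodide and the base. It sets out from 8: aqueous HCl in THF hydrolyses the acetal to the bicyclic keto aldehyde F3. Ac2O with BF3·OEt2 and Zn(OAc)2 then opens the cyclobutane by acetolysis, the C4 cation losing a methyl proton directly, and protects the aldehyde in the same operation, giving the enol acetate 1,1-diacetate F4. K2CO3 in MeOH at 0 °C cleaves the three acetates and returns to 11.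

Step 5. The tertiary radical may be reduced before it cyclizes. The addition to the aldehyde is also reversible, so ring opening of the alkoxy radical can outrun its reduction, and the silane may reduce the aldehyde. The fallback changes the way the radical is made and trapped. It sets out from 11: dry HBr in CH2Cl2 at −78 °C adds to the isopropenyl group in the Markovnikov sense to give the tertiary bromide F5. Slow addition of Bu3SnH with 2,2'-azobis(2-methylpropionitrile) in toluene at 80 °C then generates the same C4 radical by bromine abstraction. The stannane traps the alkoxy radical at close to the diffusion limit, and the sequence returns at 12.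

Step 7. The C3 lithium alkoxide may interfere through aggregation or competing O-sulfonylation, and excess base may deprotonate the enoate at its γ-position. The fallback removes the free hydroxyl. It sets out from 13: Et3SiCl and imidazole give the triethylsilyl ether F6. KN(SiMe3)2 (1.1 equiv) and PhNTf2 at −78 °C give the silylated enol triflate F7. The Negishi conditions of step 8 give the silylated methyl alkene F8, and 1 M HCl in THF removes the silyl group, returning to 16.

Step 10. Hydride delivery may be only partly equatorial, or the enoate may be reduced in the 1,4 sense. The fallback moves the ketone reduction to the end, where no conjugate acceptor is left. It sets out from 16: i-Bu2AlH gives the diol F9 (C3 epimers), and acylation with 20 under the conditions of step 12 gives the hydroxy ester F10. DMP oxidizes this to the keto ester F11, and LiBH(s-Bu)3 at −78 °C, which leaves a saturated ester alone, returns the route at 21.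

## Further compounds

F1 | step 2 | 2-{2-[2,6,6-trimethyl-4-(trimethylsilyloxy)bicyclo[3.1.1]hept-3-en-2-yl]ethyl}-1,3-dioxolane (C10 as in 21) | C1=C(O[Si](C)(C)C)[C@H]2C[C@H](C2(C)C)[C@@]1(C)CCC3OCCO3
F2 | step 2 | lithium 4-[2-(1,3-dioxolan-2-yl)ethyl]-4,6,6-trimethylbicyclo[3.1.1]hept-2-en-2-olate | C1=C(O[Li])[C@H]2C[C@H](C2(C)C)[C@@]1(C)CCC3OCCO3
F3 | step 4 | ethyl (2E)-3-methyl-5-[4,6,6-trimethyl-2-oxo-4-(3-oxopropyl)bicyclo[3.1.1]heptan-3-yl]pent-2-enoate (C9 epimers) | CCOC(=O)/C=C(\C)CCC1C(=O)[C@H]2C[C@H](C2(C)C)[C@@]1(C)CCC=O
F4 | step 4 | ethyl (2E)-5-[6-acetoxy-2-(3,3-diacetoxypropyl)-2-methyl-3-(prop-1-en-2-yl)cyclohex-5-en-1-yl]-3-methylpent-2-enoate (C9 epimers) | CCOC(=O)/C=C(\C)CCC1C(OC(C)=O)=CC[C@H](C(C)=C)[C@@]1(C)CCC(OC(C)=O)OC(C)=O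
F5 | step 5 | ethyl (2E)-5-[3-(2-bromopropan-2-yl)-2-methyl-6-oxo-2-(3-oxopropyl)cyclohexyl]-3-methylpent-2-enoate (C9 epimers) | CCOC(=O)/C=C(\C)CCC1C(=O)CC[C@H](C(C)(C)Br)[C@@]1(C)CCC=O
F6 | step 7 | ethyl (2E)-3-methyl-5-[5,5,8a-trimethyl-2-oxo-6-(triethylsilyloxy)decahydronaphthalen-1-yl]pent-2-enoate (C3 epimers) | CCOC(=O)/C=C(\C)CC[C@@H]1C(=O)CC[C@@H]2C(C)(C)C(O[Si](CC)(CC)CC)CC[C@@]12C
F7 | step 7 | ethyl (2E)-3-methyl-5-[5,5,8a-trimethyl-6-(triethylsilyloxy)-2-(trifluoromethylsulfonyloxy)-1,4,4a,5,6,7,8,8a-octahydronaphthalen-1-yl]pent-2-enoate (C3 epimers) | CCOC(=O)/C=C(\C)CC[C@@H]1C(OS(=O)(=O)C(F)(F)F)=CC[C@@H]2C(C)(C)C(O[Si](CC)(CC)CC)CC[C@@]12C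
F8 | step 7 | ethyl (2E)-3-methyl-5-[2,5,5,8a-tetramethyl-6-(triethylsilyloxy)-1,4,4a,5,6,7,8,8a-octahydronaphthalen-1-yl]pent-2-enoate (C3 epimers) | CCOC(=O)/C=C(\C)CC[C@@H]1C(C)=CC[C@@H]2C(C)(C)C(O[Si](CC)(CC)CC)CC[C@@]12C
F9 | step 10 | (2E)-5-(6-hydroxy-2,5,5,8a-tetramethyl-1,4,4a,5,6,7,8,8a-octahydronaphthalen-1-yl)-3-methylpent-2-en-1-ol (C3 epimers) | OC/C=C(\C)CC[C@@H]1C(C)=CC[C@@H]2C(C)(C)C(O)CC[C@@]12C
F10 | step 10 | (2E)-5-(6-hydroxy-2,5,5,8a-tetramethyl-1,4,4a,5,6,7,8,8a-octahydronaphthalen-1-yl)-3-methylpent-2-en-1-yl (3S)-3-methylpentanoate (C3 epimers) | CC[C@H](C)CC(=O)OC/C=C(\C)CC[C@@H]1C(C)=CC[C@@H]2C(C)(C)C(O)CC[C@@]12C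
F11 | step 10 | (2E)-3-methyl-5-(2,5,5,8a-tetramethyl-6-oxo-1,4,4a,5,6,7,8,8a-octahydronaphthalen-1-yl)pent-2-en-1-yl (3S)-3-methylpentanoate | CC[C@H](C)CC(=O)OC/C=C(\C)CC[C@@H]1C(C)=CC[C@@H]2C(C)(C)C(=O)CC[C@@]12C
A1 | alternative 1 | 5-ethenyl-1,4a,6-trimethyl-5,8-dihydronaphthalen-2(4aH)-one (C9 and C10 as in the target) | C=C[C@@H]1C(C)=CCC2=C(C)C(=O)C=C[C@@]12C
A2 | alternative 1 | methyl (2E,4Z)-6-(3-hydroxy-2,6-dimethylphenyl)-4-methylhexa-2,4-dien-1-yl carbonate | COC(=O)OC/C=C/C(C)=C\Cc1c(C)c(O)ccc1C
A3 | alternative 2 | (4R)-4-benzyl-3-(2,5,5,8a-tetramethyl-6-oxo-1,2,4a,5,6,7,8,8a-octahydronaphthalene-1-carbonyl)-1,3-oxazolidin-2-one (C5, C9 and C10 as in the target) | O=C1OC[C@@H](Cc2ccccc2)N1C(=O)[C@@H]3[C@H](C)C=C[C@@H]4C(C)(C)C(=O)CC[C@@]34C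
A4 | alternative 2 | (4R)-4-benzyl-3-[(2E,8E,10E)-3,7,7-trimethyl-6-oxododeca-2,8,10-trienoyl]-1,3-oxazolidin-2-one | O=C1OC[C@@H](Cc2ccccc2)N1C(=O)/C=C(\C)CCC(=O)C(C)(C)/C=C/C=C/C
A5 | alternative 3 | 3-hydroxydrima-5,8-dien-11-oic acid 11,3-lactone (C3 and C10 as in the target) | O=C1O[C@H]2CC[C@@]3(C)C1=C(C)CC=C3C2(C)C
A6 | alternative 3 | (1S)-3-ethenyl-2,2,4-trimethylcyclohex-3-en-1-yl but-2-ynoate | CC#CC(=O)O[C@H]1CCC(C)=C(C=C)C1(C)C
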